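**Assumption:** lignan numbering is used; the SMILES is read as [(2S,3R,4R)-4-[(R)-hydroxy(4-hydroxy-3-methoxyphenyl)methyl]-2-(4-hydroxy-3-methoxyphenyl)oxolan-3-yl]methanol, i.e. 7R,8R,7'S,8'R (2-aryl/3-CH2OH trans, 3-CH2OH/4-CH(OH)Ar cis).

## Retrosynthetic overview

1. Target ⇐ fluoride removal of one TBS (7-OH) and one TIPS (phenol) group.
2. Tetrahydrofuran (the only ring of the target, formed last): C7'–O bond by a 5-exo intramolecular oxa-Michael (1,6-conjugate) addition of the C9 hydroxyl to a p-quinone methide, generated with DDQ from a phenolic 1,4-diol; this sets C7'.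
3. The diol ⇐ LiAlH4 opening of a trans-α,β-disubstituted γ-butyrolactone; C7'–C8' bond by trans alkylation of the lactone enolate with a vanillyl bromide (three steps from vanillin); this sets C8'.
4. The β-substituted γ-butyrolactone (temporary ring, formed first) ⇐ Evans MgCl2-catalysed anti-aldol (C7–C8) of a succinyl oxazolidinone with TIPS-vanillin, then silylation and reductive auxiliary removal with lactonisation; this sets C7 and C8.
5. Ring order: γ-lactone (made, later opened) → tetrahydrofuran.

## Route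

**Step 1**
Reactants: 1, vanillin
Product: 2, 3-methoxy-4-[(triisopropylsilyl)oxy]benzaldehyde
Conditions: TIPSCl, imidazole, DMF, rt
Reagents that add atoms: TIPSCl, CC(C)[Si](Cl)(C(C)C)C(C)C
Why: Phenol silylation; the aryl TIPS ether survives amine bases, hydrides, LiHMDS and DDQ and is removed only by fluoride at the end.

**Step 2**
Reactants: 3, (R)-4-benzyl-1,3-oxazolidin-2-one; 4, methyl 4-chloro-4-oxobutanoate
Product: 5, methyl 4-[(4R)-4-benzyl-2-oxo-1,3-oxazolidin-3-yl]-4-oxobutanoate
Conditions: n-BuLi, THF, −78 °C; then 4, −78 → 0 °C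
Reagents that add atoms: none (the acyl group comes from 4)
Why: N-acylation of the lithiated Evans auxiliary by the acid chloride, which is far more electrophilic than the methyl ester.

**Step 3**
Reactants: 5; 2
Product: 6, methyl (3S,4R)-3-{[(4R)-4-benzyl-2-oxo-1,3-oxazolidin-3-yl]carbonyl}-4-hydroxy-4-{3-methoxy-4-[(triisopropylsilyl)oxy]phenyl}butanoate (anti aldol)
Conditions: MgCl2 (0.2 equiv), Et3N, TMSCl, EtOAc, rt; then citric acid, MeOH, 0 °C
Reagents that add atoms: none in the isolated product (TMSCl, C[Si](C)(C)Cl, gives a transient O-TMS ether cleaved in the work-up)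
Why: Evans MgCl2-catalysed direct anti-aldol: the Mg-chelated Z-enolate is attacked by the non-enolisable aldehyde on the face opposite the benzyl group (alkylation-like sense, giving 3S = C8) through a boat transition state that gives the anti adduct (4R = C7).

**Step 4**
Reactants: 6
Product: 7, methyl (3S,4R)-3-{[(4R)-4-benzyl-2-oxo-1,3-oxazolidin-3-yl]carbonyl}-4-[(tert-butyldimethylsilyl)oxy]-4-{3-methoxy-4-[(triisopropylsilyl)oxy]phenyl}butanoate
Conditions: TBSOTf, 2,6-lutidine, CH2Cl2, −78 → 0 °C
Reagents that add atoms: TBSOTf, CC(C)(C)[Si](C)(C)OS(=O)(=O)C(F)(F)F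
Why: Silylation of the hindered benzylic alcohol, so that O7 can neither lactonise onto the ester nor compete as a nucleophile in step 11; no stereocentre is touched.

**Step 5**
Reactants: 7
Product: 8, (4R)-4-[(R)-[(tert-butyldimethylsilyl)oxy]{3-methoxy-4-[(triisopropylsilyl)oxy]phenyl}methyl]oxolan-2-one
Conditions: LiBH4 (1.2 equiv), MeOH (1.2 equiv), THF, 0 °C; aq. NH4Cl work-up
Reagents that add atoms: none
Why: Reductive removal of the auxiliary (the imide is reduced faster than the methyl ester) gives a primary alkoxide that closes the γ-lactone onto the methyl ester (5-exo-trig); the auxiliary is recovered and no stereocentre is affected.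

**Step 6**
Reactants: 1, vanillin
Product: 9, 4-formyl-2-methoxyphenyl pivalate
Conditions: PivCl, Et3N, DMAP (cat.), CH2Cl2, 0 °C → rt
Reagents that add atoms: pivaloyl chloride, CC(C)(C)C(Cl)=O
Why: Phenol acylation; the hindered pivalate tolerates NaBH4, PBr3 and a lithium enolate, and is later cleaved by LiAlH4 in the same operation that opens the lactone.

**Step 7**
Reactants: 9
Product: 10, 4-(hydroxymethyl)-2-methoxyphenyl pivalate
Conditions: NaBH4, THF/EtOH, 0 °C
Reagents that add atoms: none
Why: Chemoselective borohydride reduction of the aldehyde in the presence of the hindered aryl ester.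

**Step 8**
Reactants: 10
Product: 11, 4-(bromomethyl)-2-methoxyphenyl pivalate
Conditions: PBr3, Et2O, 0 °C
Reagents that add atoms: PBr3, BrP(Br)Br
Why: Conversion of the benzylic alcohol to the bromide; the acyloxy group keeps this benzyl bromide stable enough to handle.

**Step 9**
Reactants: 8; 11
Product: 12, 4-{[(3R,4R)-4-[(R)-[(tert-butyldimethylsilyl)oxy]{3-methoxy-4-[(triisopropylsilyl)oxy]phenyl}methyl]-2-oxooxolan-3-yl]methyl}-2-methoxyphenyl pivalate (3,4-trans)
Conditions: LiHMDS, THF, −78 °C; then 11, DMPU, −78 → −40 °C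
Reagents that add atoms: none
Why: Alkylation of the lactone lithium enolate occurs anti to the bulky C4 substituent, setting C8' (3R) trans, the relationship that becomes 8,8'-cis once the ring is switched to the tetrahydrofuran.

**Step 10**
Reactants: 12
Product: 13, (2R,3R)-2-[(R)-[(tert-butyldimethylsilyl)oxy]{3-methoxy-4-[(triisopropylsilyl)oxy]phenyl}methyl]-3-(4-hydroxy-3-methoxybenzyl)butane-1,4-diol
Conditions: LiAlH4, THF, 0 °C; Rochelle salt work-up
Reagents that add atoms: none
Why: Hydride reduction opens the lactone to the 1,4-diol and cleaves the aryl pivalate to the free phenol, while both silyl ethers survive.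

**Step 11**
Reactants: 13
Product: 14, [(2S,3R,4R)-4-[(R)-[(tert-butyldimethylsilyl)oxy]{3-methoxy-4-[(triisopropylsilyl)oxy]phenyl}methyl]-2-(4-hydroxy-3-methoxyphenyl)oxolan-3-yl]methanol
Conditions: DDQ (1.05 equiv), NaHCO3 (solid), CH2Cl2, 0 °C → rt
Reagents that add atoms: none
Why: DDQ dehydrogenates only the free 4-alkylguaiacol to its p-quinone methide, which is trapped by the C9 hydroxyl in a 5-exo-trig intramolecular oxa-Michael (1,6-conjugate) addition (the C9' hydroxyl could only form an oxetane), placing the aryl group trans to the adjacent CH2OH and so setting C7' as S.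

**Step 12**
Reactants: 14
Product: 15, target
Conditions: TBAF, AcOH (1:1), THF, 0 °C → rt; neutral work-up
Reagents that add atoms: none
Why: Fluoride desilylation removes the aryl TIPS and benzylic TBS ethers, and the acetic acid buffer keeps the p-hydroxybenzylic alcohol from ionising and closing to a furofuran.

## Compound list

1 | vanillin | COc1cc(C=O)ccc1O | starting material
2 | 3-methoxy-4-[(triisopropylsilyl)oxy]benzaldehyde | COc1cc(C=O)ccc1O[Si](C(C)C)(C(C)C)C(C)C | intermediate
3 | (R)-4-benzyl-1,3-oxazolidin-2-one | O=C1OC[C@@H](Cc2ccccc2)N1 | starting material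
4 | methyl 4-chloro-4-oxobutanoate | COC(=O)CCC(Cl)=O | starting material
5 | methyl 4-[(4R)-4-benzyl-2-oxo-1,3-oxazolidin-3-yl]-4-oxobutanoate | O=C1OC[C@@H](Cc2ccccc2)N1C(=O)CCC(=O)OC | intermediate
6 | methyl (3S,4R)-3-{[(4R)-4-benzyl-2-oxo-1,3-oxazolidin-3-yl]carbonyl}-4-hydroxy-4-{3-methoxy-4-[(triisopropylsilyl)oxy]phenyl}butanoate | O=C1OC[C@@H](Cc2ccccc2)N1C(=O)[C@@H](CC(=O)OC)[C@@H](O)c3ccc(O[Si](C(C)C)(C(C)C)C(C)C)c(OC)c3 | intermediate
7 | 4-O-TBS ether of 6 | O=C1OC[C@@H](Cc2ccccc2)N1C(=O)[C@@H](CC(=O)OC)[C@@H](O[Si](C)(C)C(C)(C)C)c3ccc(O[Si](C(C)C)(C(C)C)C(C)C)c(OC)c3 | intermediate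
8 | (4R)-4-[(R)-[(tert-butyldimethylsilyl)oxy]{3-methoxy-4-[(triisopropylsilyl)oxy]phenyl}methyl]oxolan-2-one | O=C1C[C@@H]([C@@H](O[Si](C)(C)C(C)(C)C)c2ccc(O[Si](C(C)C)(C(C)C)C(C)C)c(OC)c2)CO1 | intermediate
9 | 4-formyl-2-methoxyphenyl pivalate | COc1cc(C=O)ccc1OC(=O)C(C)(C)C | intermediate
10 | 4-(hydroxymethyl)-2-methoxyphenyl pivalate | COc1cc(CO)ccc1OC(=O)C(C)(C)C | intermediate
11 | 4-(bromomethyl)-2-methoxyphenyl pivalate | COc1cc(CBr)ccc1OC(=O)C(C)(C)C | intermediate
12 | 4-{[(3R,4R)-4-[(R)-(TBSO){3-methoxy-4-(TIPSO)phenyl}methyl]-2-oxooxolan-3-yl]methyl}-2-methoxyphenyl pivalate | COc1cc(C[C@H]2C(=O)OC[C@@H]2[C@@H](O[Si](C)(C)C(C)(C)C)c3ccc(O[Si](C(C)C)(C(C)C)C(C)C)c(OC)c3)ccc1OC(=O)C(C)(C)C | intermediate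
13 | (2R,3R)-2-[(R)-(TBSO){3-methoxy-4-(TIPSO)phenyl}methyl]-3-(4-hydroxy-3-methoxybenzyl)butane-1,4-diol | COc1cc(C[C@@H](CO)[C@H](CO)[C@@H](O[Si](C)(C)C(C)(C)C)c2ccc(O[Si](C(C)C)(C(C)C)C(C)C)c(OC)c2)ccc1O | intermediate
14 | [(2S,3R,4R)-4-[(R)-(TBSO){3-methoxy-4-(TIPSO)phenyl}methyl]-2-(4-hydroxy-3-methoxyphenyl)oxolan-3-yl]methanol | COc1cc([C@H]2OC[C@H]([C@@H](O[Si](C)(C)C(C)(C)C)c3ccc(O[Si](C(C)C)(C(C)C)C(C)C)c(OC)c3)[C@@H]2CO)ccc1O | intermediate
15 | [(2S,3R,4R)-4-[(R)-hydroxy(4-hydroxy-3-methoxyphenyl)methyl]-2-(4-hydroxy-3-methoxyphenyl)oxolan-3-yl]methanol | COc1cc([C@H]2OC[C@H]([C@@H](O)c3ccc(O)c(OC)c3)[C@@H]2CO)ccc1O | target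

## Summary

**Total steps:** 12.

**Longest linear sequence:** 8 steps (step 1 or 2 → 3 → 4 → 5 → 9 → 10 → 11 → 12), which is two thirds of the total. The bromide branch (steps 6–8) joins at step 9.

**Steps most likely to fail, with fallbacks:**

1. **Step 11 (DDQ quinone-methide generation and oxa-Michael closure).** Risks are over-oxidation of the product phenol, tautomerisation of the quinone methide to a styrene, Friedel–Crafts closure onto the other arene, and imperfect trans selectivity at C7'. Fallback: build C7' at the alcohol oxidation level instead. Run an aldol of the enolate of 8 with aldehyde 9 in place of the alkylation, reduce with LiAlH4, and close the ring from the resulting p-hydroxybenzylic alcohol by eliminative (redox-neutral) quinone-methide formation under mild base and gentle warming.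

2. **Step 3 (Mg anti-aldol with an electron-rich aldehyde and a succinate side chain).** Risks are low conversion, low diastereoselectivity, or the opposite facial sense from the one assumed. Fallback: a substrate-controlled Fráter–Seebach route. Noyori hydrogenation of methyl 3-aryl-3-oxopropanoate gives the (R)-β-hydroxy ester, and anti-selective alkylation of its dianion with tert-butyl bromoacetate gives the same C7/C8 anti array.

3. **Step 5 (imide reduction next to a methyl ester, with in situ lactonisation).** Risks are over-reduction of the ester or lactone, and silyl migration from O7 to O9. Fallback: reduce 7 exhaustively with LiAlH4 to the 1,4-diol, then oxidise the less hindered primary alcohol selectively with TEMPO/PhI(OAc)2 to re-form lactone 8.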